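**Plan**

- Retrosynthesis: the C3 angelate and the C5 silyl group come off last. The enone (C11=O, C9=C10) is a 1,2-transposed C10 ketone. The cyclobutane bond C2–C8 is then cut to a cis-fused bicyclo[5.4.0]undecadienone with a C2–C3 epoxide. Further cuts are C2=C3 (metathesis), C4–C5 (allylation) and C6–C7 (Claisen shift), back to (S)-carvone.
- Forward: ring C (six-membered) is bought as carvone, the quaternary C6 is put on C7, the C4/C5 arm is added with the isovalerate already on C4, the seven-membered ring is closed at C2=C3, and the cyclobutane is closed last across both rings.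
- Enabling feature: C8 is the β-carbon of a 2-methylcyclohex-2-enone (C10=O, C9=C8), and C2 is a tertiary carbon next to the oxygenated C3. A C2–C3 epoxide on the seven-membered ring therefore opens to a C2 radical 1,4 to C8, which closes the four-membered ring and leaves the C3 oxygen in place.
- Stereochemistry: C1 from carvone; C7 relayed by the suprafacial Claisen shift from a C–O bond set by directed epoxidation; C4/C5 by the iridium catalyst; C3 by convex-face epoxidation; C2 and C8 fixed by the cis ring fusion during the ring closure.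

Key step: step 13

Remark (locants): the tricyclo[5.4.0.0^2,8]undecane numbering of the target is used for all compounds: C1 and C7 ring-fusion CH, C2 C(CH3), C3 (O-angeloyl), C4 (O-isovaleryl), C5 (OH), C6 CMe2, C8 cyclobutane CH, C9 =C(CH3), C10 =CH, C11 C=O.

Assumption: in step 8 the ligand is written as (R)-SEGPHOS on the assumption that it directs attack to the re face of aldehyde 14; if the sense is the opposite, (S)-SEGPHOS is used.

Assumption: ketone 21 is drawn as the kinetic C9 epimer; this centre becomes sp2 in step 14, so either epimer serves.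

**Route**

Step 1
Reactants: 1 (S)-(+)-carvone
Product: 2 (1S,5S)-cis-carveol
Conditions: NaBH4, CeCl3·7H2O, MeOH, −20 °C
Reagents that add atoms: none
Why: Luche reduction; 1,2-selective axial hydride delivery should give the equatorial C10 alcohol cis to the isopropenyl group at C1.

Step 2
Reactants: 2 (1S,5S)-cis-carveol
Product: 3 cis-carveol 8,9-epoxide (oxirane syn to the hydroxyl)
Conditions: VO(acac)2 (cat.), t-BuOOH, CH2Cl2, 0 °C → rt
Reagents that add atoms: tert-butyl hydroperoxide, CC(C)(C)OO
Why: Hydroxyl-directed vanadium epoxidation (Sharpless) should deliver oxygen syn to C10–OH, which puts the C9–O bond cis to the isopropenyl group and leaves the isopropenyl alkene untouched.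

Step 3
Reactants: 3 cis-carveol 8,9-epoxide
Product: 5 (1S,2R,5R)-2-methyl-5-(prop-1-en-2-yl)cyclohex-3-ene-1,2-diol, via hydroxy selenide 4 (not isolated)
Conditions: (PhSe)2, NaBH4, EtOH, 80 °C; then 30% H2O2, THF, 0 °C → rt
Reagents that add atoms: none
Why: Sharpless–Lauer sequence; PhSe− opens the epoxide by SN2 attack at the secondary C8, and selenoxide syn-elimination away from the carbinol gives the C7=C8 alkene with the tertiary C9–O bond unchanged.

Step 4
Reactants: 5 allylic diol
Product: 6 bis(2-methylpropanoate) of diol 5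
Conditions: n-BuLi (2.1 equiv), THF, −78 °C; then isobutyryl chloride, −78 °C → rt
Reagents that add atoms: isobutyryl chloride, CC(C)C(=O)Cl
Why: O-acylation of the dilithium dialkoxide should esterify the tertiary allylic hydroxyl as well as the secondary one; no stereocentre is touched.

Step 5
Reactants: 6 bis(2-methylpropanoate)
Product: 9 all-cis 2-[4-(isobutyryloxy)-3-methyl-6-(prop-1-en-2-yl)cyclohex-2-en-1-yl]-2-methylpropanoic acid, via bis(silyl ketene acetal) 7 (not isolated), via rearranged silyl ester 8 (not isolated)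
Conditions: LiN(iPr)2 (2.5 equiv), Me3SiCl, Et3N, THF, −78 °C → 65 °C; then 1 M HCl
Reagents that add atoms: none
Why: Ireland–Claisen rearrangement; the ketene acetal of the tertiary allylic ester shifts suprafacially, so the C6–C7 bond should form on the face that carried the C9–O bond, cis to the isopropenyl group, while the second ester only forms a ketene acetal that is hydrolysed back.

Step 6
Reactants: 9 acid ester
Product: 10 all-cis 4-(1-hydroxy-2-methylpropan-2-yl)-2-methyl-5-(prop-1-en-2-yl)cyclohex-2-en-1-ol
Conditions: LiAlH4, THF, 0 → 65 °C; then H2O, aq. NaOH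
Reagents that add atoms: none
Why: Hydride reduction should convert the neopentyl acid into the primary alcohol and cleave the isobutyrate in the same operation.

Step 7
Reactants: 11 acrolein; 12 isovaleric anhydride
Product: 13 prop-2-ene-1,1-diyl bis(3-methylbutanoate)
Conditions: FeCl3 (cat.), neat, 0 °C → rt
Reagents that add atoms: none
Why: Lewis acid catalysed acylal formation (addition of the anhydride across the aldehyde C=O) should give the allyl donor that carries the isovalerate.

Step 8
Reactants: 10 diol; 13 prop-2-ene-1,1-diyl bis(3-methylbutanoate)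
Product: 15 (3R,4S)-anti hydroxy isovalerate (C4 O-isovaleryl and C5 OH with free C10 OH), via aldehyde 14 (not isolated)
Conditions: [Ir(cod)Cl]2 (cat.), (R)-SEGPHOS, 4-cyano-3-nitrobenzoic acid, Cs2CO3 (cat.), THF, 90 °C
Reagents that add atoms: none
Why: Krische iridium-catalysed transfer-hydrogenative anti-(acyloxy)allylation; the primary alcohol is dehydrogenated to aldehyde 14, which the (E)-σ-(acyloxy)allyl iridium species attacks through a chair transition state to give the anti C4/C5 pair with the absolute sense set by the ligand, and the secondary allylic alcohol is not a substrate.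

Step 9
Reactants: 15 anti hydroxy isovalerate
Product: 16 enone (C10 ketone with C8=C9 and free C5 OH)
Conditions: MnO2, CH2Cl2, rt
Reagents that add atoms: none
Why: MnO2 should oxidise only the allylic C10 alcohol and restore the carvone-type enone whose β-carbon is C8.

Step 10
Reactants: 16 enone
Product: 17 C5 tert-butyldimethylsilyl ether of 16
Conditions: TBSOTf, 2,6-lutidine, CH2Cl2, −78 → 0 °C
Reagents that add atoms: tert-butyldimethylsilyl triflate, CC(C)(C)[Si](C)(C)OS(=O)(=O)C(F)(F)F
Why: Silylation of the remaining neopentyl C5 hydroxyl blocks acyl migration from C4 and ensures that C3–OH is later the only free hydroxyl.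

Step 11
Reactants: 17 silyl ether diene
Product: 18 cis-fused bicyclo[5.4.0]undeca-2,8-dien-10-one
Conditions: second-generation Grubbs catalyst (H2IMes)(PCy3)Cl2Ru=CHPh (cat.), toluene (0.005 M), 80 °C
Reagents that add atoms: none
Why: Ring-closing metathesis between the vinyl and isopropenyl groups should give the trisubstituted C2=C3 cycloheptene, helped by the C6 gem-dimethyl group and the cis arms on ring C; the enone alkene does not take part.

Step 12
Reactants: 18 bicyclic dienone
Product: 19 C2–C3 epoxide (oxirane on the face of H-1)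
Conditions: mCPBA, NaHCO3, CH2Cl2, 0 °C
Reagents that add atoms: 3-chloroperbenzoic acid, OOC(=O)c1cccc(Cl)c1
Why: Prilezhaev epoxidation should take the electron-rich trisubstituted alkene and not the enone, from the convex face (that of H-1) and anti to the allylic C4 acyloxy group, which sets C3.

Step 13
Reactants: 19 epoxy enone
Product: 21 tricyclic C3-hydroxy C10-ketone, via titanium enolate 20 (not isolated)
Conditions: Cp2TiCl2, Zn dust, THF, rt, to give Cp2TiCl (trivalent titanium); added slowly to 19 in THF (0.01 M), rt; then aq. NaH2PO4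
Reagents that add atoms: none
Why: Cp2TiCl opens the epoxide by single-electron transfer at the more substituted C2–O bond, giving a tertiary C2 radical with a titanium alkoxide on C3; the radical adds to C8, the enone β-carbon, and a second Cp2TiCl reduces the α-keto radical to titanium enolate 20, which makes the otherwise reversible closure irreversible. The closest known reaction type is the titanocene-mediated reductive epoxide opening with 4-exo-trig radical addition to an α,β-unsaturated carbonyl group, as used to make cyclobutanes and the pinane skeleton from carvone-derived epoxy enones. The cyclobutane (C1, C2, C8, C7) is closed 4-exo-trig, and the same bond completes the bicyclo[3.1.1]heptanone and the bridged seven-membered ring. C2 and C8 are set by the cis ring fusion, because the C2 radical can reach C8 only from the face on which C1 holds it, so the C2 methyl should end syn to the ketone bridge; C3 keeps the configuration given by the epoxide, and C9 is set by protonation of 20 and lost again in step 14. The step needs regioselective C–O homolysis (secured by the tertiary versus secondary difference) and ring closure faster than interception of the radical by a second titanocene with β-hydride elimination (favoured by high dilution, slow addition and the 1,3-diaxial proximity of C2 and C8 when the bulky C6 sits equatorial on ring C).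

Step 14
Reactants: 21 tricyclic ketone
Product: 22 diosphenol (C11 ketone with C10 enol OH and C9=C10)
Conditions: SeO2, 1,4-dioxane, H2O (trace), 90 °C
Reagents that add atoms: selenium dioxide, O=[Se]=O
Why: Riley oxidation should attack the α-methylene C11 and not the α-methine C9, and the 1,2-dione can enolise only toward C9 because C1 is a bridgehead.

Step 15
Reactants: 22 diosphenol
Product: 23 C10 enol triflate
Conditions: PhNTf2, Et3N, DMAP (cat.), CH2Cl2, 0 °C → rt
Reagents that add atoms: N-phenylbis(trifluoromethanesulfonimide), O=S(=O)(N(c1ccccc1)S(=O)(=O)C(F)(F)F)C(F)(F)F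
Why: The acidic diosphenol hydroxyl should be O-triflated selectively, the hindered secondary C3 hydroxyl being inert to PhNTf2.

Step 16
Reactants: 23 enol triflate
Product: 24 C3-hydroxy enone (C11 ketone with C9=C10)
Conditions: Pd(OAc)2 (cat.), PPh3, HCO2H, Et3N, DMF, 60 °C
Reagents that add atoms: none
Why: Palladium-catalysed formate reduction of an enol triflate (Cacchi conditions: oxidative addition, formate exchange, decarboxylation, reductive elimination) should remove the C10 oxygen and complete the 1,2-carbonyl transposition.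

Step 17
Reactants: 24 C3-hydroxy enone
Product: 25 C3 angelate (C5 silyl ether of the target)
Conditions: angelic acid, 2,4,6-trichlorobenzoyl chloride, Et3N, toluene, rt; then 24, 80 °C
Reagents that add atoms: angelic acid, C/C=C(/C)C(=O)O
Why: Yamaguchi-type mixed anhydride acylation without a nucleophilic catalyst should esterify the only free hydroxyl while keeping the Z geometry of the angelate.

Step 18
Reactants: 25 silyl ether
Product: 26 CNP0251293.1
Conditions: HF·pyridine, pyridine, THF, 0 °C → rt
Reagents that add atoms: none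
Why: Fluoride-mediated cleavage of the silyl ether under buffered acidic conditions should free C5–OH without ester migration or angelate isomerisation.

**Compound list**

1 | (S)-(+)-carvone, (5S)-2-methyl-5-(prop-1-en-2-yl)cyclohex-2-en-1-one | CC1=CC[C@@H](CC1=O)C(C)=C | starting material
2 | (1S,5S)-cis-carveol (OH cis to isopropenyl) | CC1=CC[C@@H](C[C@@H]1O)C(C)=C | intermediate
3 | cis-carveol 8,9-epoxide (carveol 2,3-position), oxirane cis to OH and to isopropenyl | C[C@@]12O[C@@H]1C[C@@H](C[C@@H]2O)C(C)=C | intermediate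
4 | hydroxy selenide, 2-methyl-3-(phenylselanyl)-5-(prop-1-en-2-yl)cyclohexane-1,2-diol, both OH cis to isopropenyl, SePh trans (not isolated) | C[C@@]1(O)[C@@H]([Se]c2ccccc2)C[C@@H](C[C@@H]1O)C(C)=C | intermediate
5 | (1S,2R,5R)-2-methyl-5-(prop-1-en-2-yl)cyclohex-3-ene-1,2-diol (both OH cis to isopropenyl) | C[C@@]1(O)C=C[C@@H](C[C@@H]1O)C(C)=C | intermediate
6 | bis(2-methylpropanoate) of 5 | C[C@@]1(OC(=O)C(C)C)C=C[C@@H](C[C@@H]1OC(=O)C(C)C)C(C)=C | intermediate
7 | bis(trimethylsilyl ketene acetal) of 6 (not isolated) | C[C@@]1(OC(O[Si](C)(C)C)=C(C)C)C=C[C@@H](C[C@@H]1OC(O[Si](C)(C)C)=C(C)C)C(C)=C | intermediate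
8 | trimethylsilyl ester formed by the [3,3] shift, second ketene acetal still in place (not isolated) | CC1=C[C@@H]([C@@H](C[C@@H]1OC(O[Si](C)(C)C)=C(C)C)C(C)=C)C(C)(C)C(=O)O[Si](C)(C)C | intermediate
9 | all-cis 2-[4-(isobutyryloxy)-3-methyl-6-(prop-1-en-2-yl)cyclohex-2-en-1-yl]-2-methylpropanoic acid | CC1=C[C@@H]([C@@H](C[C@@H]1OC(=O)C(C)C)C(C)=C)C(C)(C)C(=O)O | intermediate
10 | all-cis 4-(1-hydroxy-2-methylpropan-2-yl)-2-methyl-5-(prop-1-en-2-yl)cyclohex-2-en-1-ol | CC1=C[C@@H]([C@@H](C[C@@H]1O)C(C)=C)C(C)(C)CO | intermediate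
11 | acrolein | C=CC=O | starting material
12 | isovaleric anhydride (3-methylbutanoic anhydride) | CC(C)CC(=O)OC(=O)CC(C)C | starting material
13 | prop-2-ene-1,1-diyl bis(3-methylbutanoate) | C=CC(OC(=O)CC(C)C)OC(=O)CC(C)C | intermediate
14 | all-cis 2-[4-hydroxy-3-methyl-6-(prop-1-en-2-yl)cyclohex-2-en-1-yl]-2-methylpropanal (not isolated) | CC1=C[C@@H]([C@@H](C[C@@H]1O)C(C)=C)C(C)(C)C=O | intermediate
15 | (3R,4S)-4-hydroxy-5-methyl-5-[all-cis-4-hydroxy-3-methyl-6-(prop-1-en-2-yl)cyclohex-2-en-1-yl]hex-1-en-3-yl 3-methylbutanoate (anti) | C=C[C@@H](OC(=O)CC(C)C)[C@@H](O)C(C)(C)[C@H]1C=C(C)[C@@H](O)C[C@H]1C(C)=C | intermediate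
16 | (3R,4S)-4-hydroxy-5-methyl-5-[cis-3-methyl-4-oxo-6-(prop-1-en-2-yl)cyclohex-2-en-1-yl]hex-1-en-3-yl 3-methylbutanoate | C=C[C@@H](OC(=O)CC(C)C)[C@@H](O)C(C)(C)[C@H]1C=C(C)C(=O)C[C@H]1C(C)=C | intermediate
17 | C5 tert-butyldimethylsilyl ether of 16 | C=C[C@@H](OC(=O)CC(C)C)[C@@H](O[Si](C)(C)C(C)(C)C)C(C)(C)[C@H]1C=C(C)C(=O)C[C@H]1C(C)=C | intermediate
18 | cis-fused 5-(TBSO)-2,6,6,9-tetramethyl-10-oxobicyclo[5.4.0]undeca-2,8-dien-4-yl 3-methylbutanoate (H-1 and H-7 cis; C4 and C5 oxygens cis to each other, on the face of ring C) | CC1=C[C@@H](OC(=O)CC(C)C)[C@@H](O[Si](C)(C)C(C)(C)C)C(C)(C)[C@H]2C=C(C)C(=O)C[C@@H]12 | intermediate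
19 | C2–C3 epoxide of 18, oxirane on the face of H-1 and anti to the C4 ester | C[C@@]12O[C@@H]1[C@@H](OC(=O)CC(C)C)[C@@H](O[Si](C)(C)C(C)(C)C)C(C)(C)[C@H]3C=C(C)C(=O)C[C@@H]23 | intermediate
20 | titanium enolate: C3 titanocene alkoxide and C10 titanocene enolate of the closed tricycle (not isolated) | Cl[Ti](C4C=CC=C4)(C5C=CC=C5)O[C@@H]1[C@@H](OC(=O)CC(C)C)[C@@H](O[Si](C)(C)C(C)(C)C)C(C)(C)[C@@H]2[C@H]3CC(O[Ti](Cl)(C6C=CC=C6)C7C=CC=C7)=C(C)[C@@H]2[C@@]13C | intermediate
21 | 3-hydroxy-2,6,6,9-tetramethyl-10-oxo-5-(TBSO)tricyclo[5.4.0.0^2,8]undecan-4-yl 3-methylbutanoate (C9 methyl drawn syn to the C2 bridge) | O[C@@H]1[C@@H](OC(=O)CC(C)C)[C@@H](O[Si](C)(C)C(C)(C)C)C(C)(C)[C@@H]2[C@H]3CC(=O)[C@H](C)[C@@H]2[C@@]13C | intermediate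
22 | 3,10-dihydroxy-2,6,6,9-tetramethyl-11-oxo-5-(TBSO)tricyclo[5.4.0.0^2,8]undec-9-en-4-yl 3-methylbutanoate (diosphenol) | O[C@@H]1[C@@H](OC(=O)CC(C)C)[C@@H](O[Si](C)(C)C(C)(C)C)C(C)(C)[C@@H]2[C@H]3C(=O)C(O)=C(C)[C@@H]2[C@@]13C | intermediate
23 | C10 enol triflate of 22 | O[C@@H]1[C@@H](OC(=O)CC(C)C)[C@@H](O[Si](C)(C)C(C)(C)C)C(C)(C)[C@@H]2[C@H]3C(=O)C(OS(=O)(=O)C(F)(F)F)=C(C)[C@@H]2[C@@]13C | intermediate
24 | 3-hydroxy-2,6,6,9-tetramethyl-11-oxo-5-(TBSO)tricyclo[5.4.0.0^2,8]undec-9-en-4-yl 3-methylbutanoate | O[C@@H]1[C@@H](OC(=O)CC(C)C)[C@@H](O[Si](C)(C)C(C)(C)C)C(C)(C)[C@@H]2[C@H]3C(=O)C=C(C)[C@@H]2[C@@]13C | intermediate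
25 | C3 angelate of 24 (C5 silyl ether of the target) | C/C=C(/C)C(=O)O[C@@H]1[C@@H](OC(=O)CC(C)C)[C@@H](O[Si](C)(C)C(C)(C)C)C(C)(C)[C@@H]2[C@H]3C(=O)C=C(C)[C@@H]2[C@@]13C | intermediate
26 | CNP0251293.1, 3-(angeloyloxy)-5-hydroxy-4-(3-methylbutanoyloxy)-2,6,6,9-tetramethyltricyclo[5.4.0.0^2,8]undec-9-en-11-one (C3 oxygen trans to the cis C4/C5 oxygens) | C/C=C(/C)C(=O)O[C@@H]1[C@@H](OC(=O)CC(C)C)[C@@H](O)C(C)(C)[C@@H]2[C@H]3C(=O)C=C(C)[C@@H]2[C@@]13C | target

**Step count and risks**

Total step count: 18. Longest linear sequence: 17 steps (steps 1–6 and 8–18, from carvone 1 to 26); step 7 is a one-step side branch.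

Steps most likely to fail:

Step 13 (cyclobutane closure). Interception of the tertiary C2 radical by a second titanocene followed by β-hydride elimination, or reversal of the strained 4-exo closure, may outrun ring closure. Fallback: starting from epoxide 19, the opening is run concentrated with excess Cp2TiCl so that this interception becomes the main path and gives the exocyclic allylic alcohol F1 (C2=CH2 with C3–OH of the required configuration). The C2 radical is then regenerated from the 1,1-disubstituted alkene by metal hydride hydrogen-atom transfer (Fe(acac)3, PhSiH3, EtOH, 60 °C), with no titanium present to intercept it. Addition to C8 and reduction of the α-keto radical should return the route at ketone 21.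

Step 8 (iridium allylation). Dehydrogenation and carbonyl addition at the neopentyl carbinol may be too slow with the isovalerate donor, and acyl migration to C5 or loss of anti selectivity may follow on prolonged heating. Fallback: starting from diol 10, Dess–Martin periodinane oxidises both hydroxyls to the keto aldehyde F2. Reagent-controlled allylboration follows with [(E)-γ-(1,3,2-dioxaborinan-2-yl)allyl]B(Ipc)2 (Ipc2BH from (−)-α-pinene, −78 °C), then C–B oxidation with Me3NO, to give the anti-diol F3. Selective acylation of the less hindered allylic C4 hydroxyl (isovaleryl chloride, 2,4,6-collidine, CH2Cl2, −40 °C) returns the route at enone 16.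

Step 17 (angelate). Acylation of the hindered C3 hydroxyl may be slow enough for the activated angelate to isomerise to the tiglate, or for the C4 ester to migrate. Fallback: starting from alcohol 24, coupling with 2-[bis(2,2,2-trifluoroethoxy)phosphoryl]propanoic acid (DCC, DMAP, CH2Cl2) gives the phosphonate ester F4 (mixture at the phosphonate α-carbon). Still–Gennari olefination with acetaldehyde (KN(SiMe3)2, 18-crown-6, THF, −78 °C) then builds the Z-alkene on the ester already in place and returns the route at 25.

Further compounds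
F1 | step 13 | exocyclic allylic alcohol, 3-hydroxy-6,6,9-trimethyl-2-methylidene-10-oxo-5-(TBSO)bicyclo[5.4.0]undec-8-en-4-yl 3-methylbutanoate | C=C1[C@H](O)[C@@H](OC(=O)CC(C)C)[C@@H](O[Si](C)(C)C(C)(C)C)C(C)(C)[C@H]2C=C(C)C(=O)C[C@@H]12
F2 | step 8 | keto aldehyde, 2-methyl-2-[cis-3-methyl-4-oxo-6-(prop-1-en-2-yl)cyclohex-2-en-1-yl]propanal | CC1=C[C@@H]([C@@H](CC1=O)C(C)=C)C(C)(C)C=O
F3 | step 8 | anti-diol, (3R,4S)-5-methyl-5-[cis-3-methyl-4-oxo-6-(prop-1-en-2-yl)cyclohex-2-en-1-yl]hex-1-ene-3,4-diol | C=C[C@@H](O)[C@@H](O)C(C)(C)[C@H]1C=C(C)C(=O)C[C@H]1C(C)=C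
F4 | step 17 | phosphonate ester, C3 2-[bis(2,2,2-trifluoroethoxy)phosphoryl]propanoate of 24 | CC(P(=O)(OCC(F)(F)F)OCC(F)(F)F)C(=O)O[C@@H]1[C@@H](OC(=O)CC(C)C)[C@@H](O[Si](C)(C)C(C)(C)C)C(C)(C)[C@@H]2[C@H]3C(=O)C=C(C)[C@@H]2[C@@]13C
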